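**Strategy**

- Retrosynthesis, in chromone numbering: the C5 O–CH3 bond is cut first (protecting group), then O1–C2 (opens the pyranone to an ortho-hydroxyaryl ynone), then C8a–O1 together with C4a–C4 (gives 3-methoxybenzyne and octadec-2-ynoic acid), then C3–C4 (CO2) and C2–C1′ (acetylide plus C15 bromide).
- Forward: the C18 ynoic acid is built by acetylide alkylation and carboxylation, joined to the purchased benzene ring across the aryne bond, the pyranone ring is closed by O1–C2 bond formation, and the C5 phenol is unmasked last.
- Enabling feature: C8a and C4a of the benzo ring carry O1 and the C4 carbonyl on neighbouring carbons, with the oxygenated C5 as the third contiguous substituent. A 3-alkoxybenzyne delivers exactly this 1,2,3-pattern when an oxygen nucleophile enters meta to the alkoxy group and the ortho anion then captures an acyl group.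
- Stereochemistry: the target has no stereocentre and no stereogenic double bond, so nothing has to be set.

Key step: step 3

Remark on the chemistry: compounds 2 and 7 are taken as purchased. Simple O–H salt forms of numbered compounds (carboxylates, phenoxides before work-up) are not numbered separately.

**Step 1**
Reactants: 1 1-bromopentadecane; 2 lithium acetylide ethylenediamine complex (LiC≡CH·H2NCH2CH2NH2)
Product: 3 1-heptadecyne
Conditions: 2 (1.5 equiv), DMSO/THF, 10 °C to rt; then H2O
Reagents that add atoms: none
Why: SN2 alkylation of a metal acetylide; the monolithiated acetylene is a small, strong carbon nucleophile in dipolar aprotic DMSO, the unbranched primary bromide should favour substitution over E2, and dialkylation is excluded because the complex carries only one C–Li bond.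

**Step 2**
Reactants: 3 1-heptadecyne; 4 carbon dioxide
Product: 6 octadec-2-ynoic acid, via lithium heptadec-1-yn-1-ide 5 (not isolated)
Conditions: n-BuLi (1.05 equiv), THF, −78 °C; CO2, −78 °C to rt; then aq HCl
Reagents that add atoms: none
Why: Deprotonation of the terminal alkyne by n-BuLi and carboxylation of the lithium acetylide with CO2 is the standard entry to 2-alkynoic acids; the lithium alkynoate should be inert to further acetylide at low temperature, and acidification releases the acid.

**Step 3**
Reactants: 6 octadec-2-ynoic acid; 7 3-methoxy-2-(trimethylsilyl)phenyl trifluoromethanesulfonate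
Product: 10 1-(2-hydroxy-6-methoxyphenyl)octadec-2-yn-1-one, via 3-methoxybenzyne 8 (not isolated), via cesium 2-methoxy-6-(octadec-2-ynoyloxy)phenide 9 (not isolated)
Conditions: 7 (1.5 equiv), CsF (4 equiv), THF, 125 °C, sealed tube; then aq NH4Cl
Reagents that add atoms: none
Why: Fluoride strips the silyl group of 7 and triflate leaves to give aryne 8; the cesium salt of 6 adds through a carboxylate oxygen to the aryne carbon meta to OMe, which puts the negative charge on the carbon flanked by the new ester oxygen and the methoxy group (9). This aryl anion attacks its own ester carbonyl (4-exo-trig) and the strained four-membered alkoxide reopens by C–O cleavage to the phenoxide of 10, so C8a–O1 and C4a–C4 of the target form on the two former aryne carbons and no ring remains closed in the product. The closest known reaction type is the formal insertion of arynes into the C–O bond of carboxylic acids (O-arylation, then anionic 1,3 O-to-C acyl shift) giving ortho-hydroxyaryl ketones. No stereocentre is created. Regioselectivity on the aryne should come from the inductive pull of the methoxy group and the bond-angle distortion it imposes, both directing the nucleophile to the distal carbon; attack at the carbonyl rather than the alkyne β-carbon should come from the Z conformation of the aryl ester, which turns the alkyne away from the ring; acyl transfer should outpace protonation because the acid is the limiting, fully ionised partner and the aryne is released slowly by sparingly soluble CsF.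

**Step 4**
Reactants: 10 1-(2-hydroxy-6-methoxyphenyl)octadec-2-yn-1-one
Product: 12 5-methoxy-2-pentadecylchromone, via (E)-3-(diethylamino)-1-(2-hydroxy-6-methoxyphenyl)octadec-2-en-1-one 11 (not isolated)
Conditions: Et2NH (3 equiv), EtOH, rt, then reflux
Reagents that add atoms: none
Why: Amine-mediated cyclisation of an ortho-hydroxyaryl ynone; Et2NH adds to the ynone β-carbon (aza-Michael) to give enaminone 11, the phenol oxygen adds to the same carbon and the amine is expelled (addition–elimination, 6-endo-trig), which should shut off the 5-exo aurone mode, and the double-bond geometry of 11 is lost at the tetrahedral stage.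

**Step 5**
Reactants: 12 5-methoxy-2-pentadecylchromone
Product: 14 5-hydroxy-2-pentadecylchromone (target), via 5-(dichloroboryloxy)-2-pentadecylchromone 13 (not isolated)
Conditions: BCl3 (1 M in CH2Cl2, 3 equiv), CH2Cl2, −78 °C to rt; then H2O, aq HCl
Reagents that add atoms: none
Why: Chelation-assisted Lewis acid ether cleavage; BCl3 is held between the C4 carbonyl oxygen and the peri methoxy oxygen, chloride removes the methyl group by SN2 to give boron chelate 13, and aqueous acid hydrolyses the B–O bond to the hydrogen-bonded phenol, while the pyranone ring and the saturated chain should be untouched.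

**Compound list**

1 | 1-bromopentadecane | CCCCCCCCCCCCCCCBr | starting material
2 | lithium acetylide ethylenediamine complex | [Li]C#C.NCCN | starting material
3 | 1-heptadecyne | CCCCCCCCCCCCCCCC#C | intermediate
4 | carbon dioxide | O=C=O | starting material
5 | lithium heptadec-1-yn-1-ide | CCCCCCCCCCCCCCCC#C[Li] | intermediate
6 | octadec-2-ynoic acid | CCCCCCCCCCCCCCCC#CC(=O)O | intermediate
7 | 3-methoxy-2-(trimethylsilyl)phenyl trifluoromethanesulfonate | COc1cccc(OS(=O)(=O)C(F)(F)F)c1[Si](C)(C)C | starting material
8 | 3-methoxybenzyne | COC1=CC=CC#C1 | intermediate
9 | cesium 2-methoxy-6-(octadec-2-ynoyloxy)phenide (aryl anion between the ester oxygen and the methoxy group) | CCCCCCCCCCCCCCCC#CC(=O)Oc1cccc(OC)[c-]1.[Cs+] | intermediate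
10 | 1-(2-hydroxy-6-methoxyphenyl)octadec-2-yn-1-one | CCCCCCCCCCCCCCCC#CC(=O)c1c(O)cccc1OC | intermediate
11 | (E)-3-(diethylamino)-1-(2-hydroxy-6-methoxyphenyl)octadec-2-en-1-one | CCCCCCCCCCCCCCC/C(N(CC)CC)=C\C(=O)c1c(O)cccc1OC | intermediate
12 | 5-methoxy-2-pentadecylchromone | CCCCCCCCCCCCCCCc1cc(=O)c2c(OC)cccc2o1 | intermediate
13 | 5-(dichloroboryloxy)-2-pentadecylchromone (boron chelated to the C4 carbonyl) | CCCCCCCCCCCCCCCc1cc(=O)c2c(OB(Cl)Cl)cccc2o1 | intermediate
14 | 5-hydroxy-2-pentadecylchromone | CCCCCCCCCCCCCCCc1cc(=O)c2c(O)cccc2o1 | target

**Step count**

Total: 5 steps. Longest linear sequence: 5 steps (1 → 3 → 6 → 10 → 12 → 14).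

**Steps most likely to fail**

Step 3 (aryne C–O insertion). Several processes could divert it:
- protonation of aryl anion 9 before acyl transfer, which stops at the simple aryl ester;
- further O-arylation of the product phenoxide by surplus aryne;
- thermal loss of CO2 from the cesium alkynoate;
- in-flask closure of the phenoxide onto the alkyne in the 5-exo mode.

Fallback: set out from 1-heptadecyne 3 and lithiate it to 5 as in step 2. Add 2.2 equivalents of 5 to purchased 2-hydroxy-6-methoxybenzaldehyde (COc1cccc(O)c1C=O) in THF at −78 to 0 °C; the first equivalent is consumed by the phenol and returns as 3 on work-up. This should give racemic 1-(2-hydroxy-6-methoxyphenyl)octadec-2-yn-1-ol F1. Oxidation of this benzylic, propargylic alcohol with MnO2 in CH2Cl2 at rt removes the carbinol stereocentre and rejoins the route at ynone 10.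

Step 4 (ring closure). The displacement of the amine could stall at the enaminone, because the β-carbon carries a long chain beside a twisted 2,6-disubstituted aryl ketone. Direct phenoxide attack before the amine has added could also give 5-exo closure. Fallback: set out from 10 and form enaminone 11 with Et2NH at rt. Hydrolyse it with aqueous HCl in THF to 1-(2-hydroxy-6-methoxyphenyl)octadecane-1,3-dione F2. Close the ring by acid-catalysed cyclodehydration (H2SO4 in AcOH, warm), in which the phenol adds to the alkyl ketone and water is lost, so only the six-membered ring can form. This rejoins the route at 12.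

Step 1 (acetylide alkylation). The waxy bromide is sparingly soluble in DMSO, and in a poorly mixed suspension E2 loss of HBr and incomplete conversion could compete with substitution. Fallback: set out from 1 and alkylate purchased LiC≡CSiMe3 (solution in THF) in THF/DMPU at 0 °C to rt, which should give trimethyl(heptadec-1-yn-1-yl)silane F3 in a homogeneous medium. Removal of the silyl group with K2CO3 in MeOH at rt rejoins the route at 3.

**Further compounds**

F1 | step 3 | 1-(2-hydroxy-6-methoxyphenyl)octadec-2-yn-1-ol (racemic) | CCCCCCCCCCCCCCCC#CC(O)c1c(O)cccc1OC
F2 | step 4 | 1-(2-hydroxy-6-methoxyphenyl)octadecane-1,3-dione | CCCCCCCCCCCCCCCC(=O)CC(=O)c1c(O)cccc1OC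
F3 | step 1 | trimethyl(heptadec-1-yn-1-yl)silane | CCCCCCCCCCCCCCCC#C[Si](C)(C)C
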